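**Retrosynthetic overview**
1. Both C15 halves are chiral-pool flavan-3-ols. (+)-Catechin (1), as its 6,8-dibromide 2, becomes the ring-opened upper half. (+)-Epicatechin (3), taken through 4, 5 and 6 to the 8-bromo catechol ketal 7, is the intact lower half.
2. Key disconnection: the bond from the diarylmethine carbon of the propan-2-ol chain to C6 of the flavan. Forward, ring C of 2 is opened at O1–C2 to p-quinone methide 8, and C6 of 7 adds to it to give 9.
3. Enabling feature: in 2 the 4′-OH of ring B is para to C2, and C2–O1 is a benzylic aryl ether inside ring C, so the 4′-phenoxide can push out the ring A aryloxide through ring B.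
4. Rings: none is formed. The three rings of the lower unit and the two aromatic rings of the upper unit come ready-made from 3 and 1, and the only ring event is the opening of ring C of 1. The chain carbinol (S) is C3 of 1, the lower 2S,3S pair is that of 3, and the diarylmethine centre (R) is set in the key step.
5. Last disconnection: the three C–Br blocking groups and the diphenylmethylene ketal of 9 fall in one hydrogenolysis to give target 10.

Key step: step 6

Remark on the chemistry: (+)-epicatechin, (2S,3S), is taken as a purchasable starting material. Flavan numbering (O1, C2, C3, C4, ring A C5–C8, ring B primed) is used, and the chain of the upper half is numbered C1 (diarylmethine), C2 (carbinol), C3 (CH2).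

**Step 1**
Reactants: 1 (+)-catechin, (2R,3S)-2-(3,4-dihydroxyphenyl)chromane-3,5,7-triol
Product: 2 6,8-dibromo-(+)-catechin, (2R,3S)-6,8-dibromo-2-(3,4-dihydroxyphenyl)chromane-3,5,7-triol
Conditions: NBS (2.05 equiv), THF, −40 → 0 °C, Ar, dark
Reagents that add atoms: N-bromosuccinimide, O=C1CCC(=O)N1Br
Why: Electrophilic aromatic bromination, in which C6 and C8 of ring A (each ortho or para to three oxygens) react far faster than the catechol ring, so that two equivalents of NBS fill exactly the two carbons that would otherwise compete as nucleophiles later, while the bromines also make the ring A oxygen a better leaving group; no stereocentre is touched.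

**Step 2**
Reactants: 3 (+)-epicatechin, (2S,3S)-2-(3,4-dihydroxyphenyl)chromane-3,5,7-triol
Product: 4 3′,4′-O-diphenylmethylene-(+)-epicatechin, (2S,3S)-2-(2,2-diphenyl-1,3-benzodioxol-5-yl)chromane-3,5,7-triol
Conditions: Ph2CCl2 (1.3 equiv), K2CO3 (4 equiv), MeCN, 0 °C → rt, Ar
Reagents that add atoms: dichlorodiphenylmethane, ClC(Cl)(c1ccccc1)c1ccccc1
Why: Catechol-selective ketalisation by double O-alkylation with the geminal dichloride, since only the vicinal 3′,4′-oxygens can close the five-membered 1,3-benzodioxole; once the 4′-oxygen is capped ring C can no longer open, so 2S,3S is fixed from here on.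

**Step 3**
Reactants: 4 3′,4′-O-diphenylmethylene-(+)-epicatechin
Product: 5 3,5,7-tris-O-(tert-butyldimethylsilyl)-3′,4′-O-diphenylmethylene-(+)-epicatechin
Conditions: TBSCl (4.5 equiv), imidazole (9 equiv), DMF, rt → 40 °C
Reagents that add atoms: tert-butyldimethylsilyl chloride, CC(C)(C)[Si](C)(C)Cl
Why: Imidazole-promoted silyl ether formation on the two ring A phenols and the 3-OH turns ring A into a tri-ether, so that the next bromination follows the steric rule of 5,7-di-O-protected flavans.

**Step 4**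
Reactants: 5 tris-TBS ether
Product: 6 8-bromo-3,5,7-tris-O-(tert-butyldimethylsilyl)-3′,4′-O-diphenylmethylene-(+)-epicatechin
Conditions: NBS (1.0 equiv), CH2Cl2, −78 → −20 °C
Reagents that add atoms: N-bromosuccinimide, O=C1CCC(=O)N1Br
Why: Electrophilic aromatic bromination of the tri-oxygenated ring A, expected at C8 (between one OTBS and the small ring oxygen) rather than C6 (between two OTBS groups), the same preference that 5,7-di-O-alkyl flavans show, with the benzodioxole ring far less activated.

**Step 5**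
Reactants: 6 8-bromo tris-TBS ether
Product: 7 8-bromo-3′,4′-O-diphenylmethylene-(+)-epicatechin, (2S,3S)-8-bromo-2-(2,2-diphenyl-1,3-benzodioxol-5-yl)chromane-3,5,7-triol
Conditions: Bu4NF (3.5 equiv), AcOH (3.5 equiv), THF, 0 °C → rt
Reagents that add atoms: none
Why: Fluoride-induced desilylation buffered with AcOH frees the 5-, 7- and 3-hydroxyls, the aryl bromide and the ketal being inert and C2 being safe because the capped catechol cannot open ring C.

**Step 6**
Reactants: 2 6,8-dibromo-(+)-catechin; 7 8-bromo-3′,4′-O-diphenylmethylene-(+)-epicatechin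
Product: 9 (2S,3S)-8-bromo-6-[(1R,2S)-3-(3,5-dibromo-2,4,6-trihydroxyphenyl)-1-(3,4-dihydroxyphenyl)-2-hydroxypropyl]-2-(2,2-diphenyl-1,3-benzodioxol-5-yl)chromane-3,5,7-triol, via quinone methide 8 (not isolated)
Conditions: 7 (2 equiv), slow addition of 2 (1 equiv), degassed aq. Na2CO3/NaHCO3 buffer (pH ca. 11)–MeCN 1:1, Ar, 35 °C; then AcOH to pH 5
Reagents that add atoms: none
Why: At pH ca. 11 the 4′-phenoxide of 2 pushes through ring B and expels the O1 aryloxide (a better leaving group because of the two bromines), opening ring C to p-quinone methide 8 by a retro-oxa-1,6-addition; C6 of the 5,7-diphenoxide of 7 then adds 1,6 to the former C2 and rearomatisation gives 9, all O-captures of 8 (reclosure, water, phenoxide oxygen) being reversible so that the C–C bond is the sink. The closest known reaction type is the base-induced quinone-methide opening of catechin with C-arylation at C2 by phloroglucinol-type rings, the event behind the self-condensation of catechin to chalcane–flavan dimers. No ring is closed; ring C of 2 is opened. The new stereocentre C1 (R) is controlled by the adjacent carbinol (former C3, S): allylic 1,3-strain holds its C–H in the plane of the quinone methide, the CH2–aryloxide arm that has just left C2 shields one face, and the nucleophile should enter from the hydroxyl-bearing face, helped by a hydrogen bond from that OH to a phenoxide oxygen flanking C6, which amounts to inversion at C2 of catechin. The step needs chemoselectivity (only 2 may open; the catechol of 7 is tied up as the ketal, so 7 and the lower unit of 9 keep 2S,3S), regioselectivity (C8 of 7 and C6/C8 of 2 carry bromine, leaving C6 of 7 as the only free phloroglucinol-type carbon in the flask) and the facial selectivity just described.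

**Step 7**
Reactants: 9 tribromo ketal adduct
Product: 10 target, (2S,3S)-2-(3,4-dihydroxyphenyl)-6-[(1R,2S)-1-(3,4-dihydroxyphenyl)-2-hydroxy-3-(2,4,6-trihydroxyphenyl)propyl]chromane-3,5,7-triol
Conditions: H2 (1 atm), Pd(OH)2/C, NaOAc (3.3 equiv), THF–MeOH 1:1, rt
Reagents that add atoms: none
Why: Catalytic hydrogenolysis should cleave the three aryl C–Br bonds (HBr taken up by NaOAc, which keeps the medium near neutral) and the two benzhydrylic C–O bonds of the diphenylmethylene ketal, without involving any of the four stereocentres.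

**Compound list**
1 | (+)-catechin | O[C@H]1Cc2c(O)cc(O)cc2O[C@@H]1c1ccc(O)c(O)c1 | starting material
2 | 6,8-dibromo-(+)-catechin | O[C@H]1Cc2c(O)c(Br)c(O)c(Br)c2O[C@@H]1c1ccc(O)c(O)c1 | intermediate
3 | (+)-epicatechin, (2S,3S) | O[C@H]1Cc2c(O)cc(O)cc2O[C@H]1c1ccc(O)c(O)c1 | starting material
4 | 3′,4′-O-diphenylmethylene-(+)-epicatechin | O[C@H]1Cc2c(O)cc(O)cc2O[C@H]1c1ccc2OC(c3ccccc3)(c3ccccc3)Oc2c1 | intermediate
5 | 3,5,7-tris-O-TBS-3′,4′-O-diphenylmethylene-(+)-epicatechin | CC(C)(C)[Si](C)(C)O[C@H]1Cc2c(O[Si](C)(C)C(C)(C)C)cc(O[Si](C)(C)C(C)(C)C)cc2O[C@H]1c1ccc2OC(c3ccccc3)(c3ccccc3)Oc2c1 | intermediate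
6 | 8-bromo-3,5,7-tris-O-TBS-3′,4′-O-diphenylmethylene-(+)-epicatechin | CC(C)(C)[Si](C)(C)O[C@H]1Cc2c(O[Si](C)(C)C(C)(C)C)cc(O[Si](C)(C)C(C)(C)C)c(Br)c2O[C@H]1c1ccc2OC(c3ccccc3)(c3ccccc3)Oc2c1 | intermediate
7 | 8-bromo-3′,4′-O-diphenylmethylene-(+)-epicatechin | O[C@H]1Cc2c(O)cc(O)c(Br)c2O[C@H]1c1ccc2OC(c3ccccc3)(c3ccccc3)Oc2c1 | intermediate
8 | 4-[(2S)-3-(3,5-dibromo-2,4,6-trihydroxyphenyl)-2-hydroxypropylidene]-2-hydroxycyclohexa-2,5-dien-1-one (p-quinone methide, not isolated) | O=C1C(O)=CC(=C[C@@H](O)Cc2c(O)c(Br)c(O)c(Br)c2O)C=C1 | intermediate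
9 | (2S,3S)-8-bromo-6-[(1R,2S)-3-(3,5-dibromo-2,4,6-trihydroxyphenyl)-1-(3,4-dihydroxyphenyl)-2-hydroxypropyl]-2-(2,2-diphenyl-1,3-benzodioxol-5-yl)chromane-3,5,7-triol | Oc1c(Br)c(O)c(C[C@H](O)[C@H](c2ccc(O)c(O)c2)c2c(O)c(Br)c3c(c2O)C[C@H](O)[C@H](c2ccc4OC(c5ccccc5)(c5ccccc5)Oc4c2)O3)c(O)c1Br | intermediate
10 | (2S,3S)-2-(3,4-dihydroxyphenyl)-6-[(1R,2S)-1-(3,4-dihydroxyphenyl)-2-hydroxy-3-(2,4,6-trihydroxyphenyl)propyl]chromane-3,5,7-triol | Oc1cc(O)c(C[C@H](O)[C@H](c2ccc(O)c(O)c2)c2c(O)cc3c(c2O)C[C@H](O)[C@H](c2ccc(O)c(O)c2)O3)c(O)c1 | target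

**Step count and risks**
Total step count: 7. Longest linear sequence: 6 (steps 2, 3, 4, 5, 6, 7).

Steps most likely to fail:

1. Step 6. The capture of 8 may show poor facial selectivity at the diarylmethine carbon, or the attack at C6 may lose to reversible reclosure followed by slow tautomerisation of the quinone methide to an aryl ketone. The fallback changes from the anionic quinone-methide manifold to a cationic Friedel–Crafts coupling of fully O-benzylated partners, in which a neutral arene attacks a benzylic cation anti to the large CH2-aryl arm. It sets out from 2 and 3 and comes back at 10. Compound 2 is opened at pH 11 in the presence of phenylmethanethiol, the thiolate trapping quinone methide 8 to give the sulfide (2S)-1-(benzylsulfanyl)-3-(3,5-dibromo-2,4,6-trihydroxyphenyl)-1-(3,4-dihydroxyphenyl)propan-2-ol F1 (both C1 epimers, which converge later). Its five phenols are capped quickly (BnBr, Cs2CO3, DMF, 0 °C) to give (2S)-1-(benzylsulfanyl)-1-[3,4-bis(benzyloxy)phenyl]-3-[2,4,6-tris(benzyloxy)-3,5-dibromophenyl]propan-2-ol F2. In parallel 3 is benzylated (NaH, BnBr, DMF, −20 °C → rt) to 5,7,3′,4′-tetra-O-benzyl-(+)-epicatechin F3 and brominated with NBS at C8 to 8-bromo-5,7,3′,4′-tetra-O-benzyl-(+)-epicatechin F4. AgBF4 in THF–CH2Cl2 at −40 °C then removes the benzylthio group of F2, and C6 of F4 (in excess) takes up the benzylic carbon to give the nona-O-benzyl tribromo adduct F5. Hydrogenolysis (H2, Pd(OH)2/C, NaOAc) of the nine benzyl ethers and three C–Br bonds returns to 10.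

2. Step 2. Before the catechol is capped, the carbonate base may open ring C of free (+)-epicatechin through its 4′-phenoxide and so erode the 2S configuration, and Ph2CCl2 may be consumed by the ring A phenols. The fallback replaces the base-mediated double alkylation by an acid-catalysed acetal exchange, in which no phenoxide is ever formed and the ring-opening pathway is closed by mechanism. It sets out from 3 and comes back at 4: benzophenone dimethyl acetal, catalytic camphorsulfonic acid, MeCN, 50 °C with removal of methanol. No new compound is made (F0).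

3. Step 1. NBS may oxidise the free catechol to the o-quinone or over-brominate ring B. The fallback gives up the blocking of the electrophile. It sets out from 1 and comes back at 10. (+)-Catechin 1 itself is added slowly to a larger excess of 7 (4 equiv) under the conditions of step 6 at pH 12, so that capture by 7 outruns attack by the liberated phloroglucinol ring. The reaction passes through the unbrominated quinone methide 4-[(2S)-2-hydroxy-3-(2,4,6-trihydroxyphenyl)propylidene]-2-hydroxycyclohexa-2,5-dien-1-one F6 and should give (2S,3S)-8-bromo-6-[(1R,2S)-1-(3,4-dihydroxyphenyl)-2-hydroxy-3-(2,4,6-trihydroxyphenyl)propyl]-2-(2,2-diphenyl-1,3-benzodioxol-5-yl)chromane-3,5,7-triol F7. F7 is hydrogenolysed as in step 7 to 10.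

**Further compounds**
F1 | step 6 | (2S)-1-(benzylsulfanyl)-3-(3,5-dibromo-2,4,6-trihydroxyphenyl)-1-(3,4-dihydroxyphenyl)propan-2-ol (both C1 epimers) | Oc1c(Br)c(O)c(C[C@H](O)C(SCc2ccccc2)c2ccc(O)c(O)c2)c(O)c1Br
F2 | step 6 | (2S)-1-(benzylsulfanyl)-1-[3,4-bis(benzyloxy)phenyl]-3-[2,4,6-tris(benzyloxy)-3,5-dibromophenyl]propan-2-ol (both C1 epimers) | O(Cc1ccccc1)c1c(Br)c(OCc2ccccc2)c(C[C@H](O)C(SCc2ccccc2)c2ccc(OCc3ccccc3)c(OCc3ccccc3)c2)c(OCc2ccccc2)c1Br
F3 | step 6 | 5,7,3′,4′-tetra-O-benzyl-(+)-epicatechin | O[C@H]1Cc2c(OCc3ccccc3)cc(OCc3ccccc3)cc2O[C@H]1c1ccc(OCc2ccccc2)c(OCc2ccccc2)c1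
F4 | step 6 | 8-bromo-5,7,3′,4′-tetra-O-benzyl-(+)-epicatechin | O[C@H]1Cc2c(OCc3ccccc3)cc(OCc3ccccc3)c(Br)c2O[C@H]1c1ccc(OCc2ccccc2)c(OCc2ccccc2)c1
F5 | step 6 | (2S,3S)-5,7-bis(benzyloxy)-2-[3,4-bis(benzyloxy)phenyl]-6-{(1R,2S)-1-[3,4-bis(benzyloxy)phenyl]-3-[2,4,6-tris(benzyloxy)-3,5-dibromophenyl]-2-hydroxypropyl}-8-bromochroman-3-ol | O(Cc1ccccc1)c1c(Br)c(OCc2ccccc2)c(C[C@H](O)[C@H](c2ccc(OCc3ccccc3)c(OCc3ccccc3)c2)c2c(OCc3ccccc3)c(Br)c3c(c2OCc2ccccc2)C[C@H](O)[C@H](c2ccc(OCc4ccccc4)c(OCc4ccccc4)c2)O3)c(OCc2ccccc2)c1Br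
F0 | step 2 | none | none
F6 | step 1 | 4-[(2S)-2-hydroxy-3-(2,4,6-trihydroxyphenyl)propylidene]-2-hydroxycyclohexa-2,5-dien-1-one | O=C1C(O)=CC(=C[C@@H](O)Cc2c(O)cc(O)cc2O)C=C1
F7 | step 1 | (2S,3S)-8-bromo-6-[(1R,2S)-1-(3,4-dihydroxyphenyl)-2-hydroxy-3-(2,4,6-trihydroxyphenyl)propyl]-2-(2,2-diphenyl-1,3-benzodioxol-5-yl)chromane-3,5,7-triol | Oc1cc(O)c(C[C@H](O)[C@H](c2ccc(O)c(O)c2)c2c(O)c(Br)c3c(c2O)C[C@H](O)[C@H](c2ccc4OC(c5ccccc5)(c5ccccc5)Oc4c2)O3)c(O)c1
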